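**Retrosynthetic overview**

- Guaiane numbering is used, and primes mark the norbornane half. The feature the strategy rests on: quaternary C5' of the norbornane (ring C1'-C2'-C3'-C4'-C5' bridged by C2-C3) is alpha to oxygenated C6' and bonded to methyl-bearing C4'. The C4'-C5' bond is therefore the bond between a C5'=C6' enol and the inner carbon of a propargyl arm on C2'.
- The last carbocycle comes from a monovalent-gold 5-exo-dig closure of silyl enol ether 27 (linear 7-5-5-7 tetracycle) to methylene ketone 28. Exo hydrogenation, C6' reduction and lactonisation follow.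
- Compound 27 comes from enol lactone 25 by methoxide cleavage and O-silylation. Compound 25 comes from ketone 23 by a carbonyl-ene closure of C3-C5' (middle five-ring) and a syn-dehydration.
- Compound 23 comes from two santonin photoproducts. Enone 3 (from β-santonin) keeps 10α-O and brings 11R. Aldehyde 14 (from α-santonin) has its five-ring cut away and C10' inverted. The two are joined by aldol condensation at C2=C2', and a conjugate propargylation then sets C2'.
- Ring order: the two seven-ring lactones and the unprimed five-ring (photochemistry), then the middle five-ring, then the norbornane, then the primed lactone re-closed.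

Key step: step 21

Remark: β-santonin (the 11-epimer of α-santonin) is taken as a purchasable natural product, because the unprimed lactone of the target is 11R and protonation or hydrogenation at C11 of a trans-lactone returns the 11S series.

**Route**

Step 1
Reactants: 1 β-santonin
Product: 2 11-epi-isophotosantonic lactone
Conditions: hν (Hg lamp), 45 % aq. AcOH, reflux
Reagents that add atoms: water, O
Why: In this photochemical cross-conjugated cyclohexadienone rearrangement (santonin to isophotosantonic lactone type), water should open the cyclopropyl zwitterion at C10 anti to the breaking C5-C10 bond, setting 10α-OH and 1α-H while C6, C7 and the 11R methyl stay untouched.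

Step 2
Reactants: 2 11-epi-isophotosantonic lactone
Product: 3 unprimed enone (10-O-TES ether of 2)
Conditions: TESOTf, 2,6-lutidine, CH2Cl2, 0 °C
Reagents that add atoms: triethylsilyl triflate, CC[Si](CC)(CC)OS(=O)(=O)C(F)(F)F
Why: Silyl triflate silylation of a tertiary alcohol masks O10 against bases, Lewis acids and the gold step and touches no stereocentre.

Step 3
Reactants: 4 α-santonin
Product: 5 isophotosantonic lactone
Conditions: hν (Hg lamp), 45 % aq. AcOH, reflux
Reagents that add atoms: water, O
Why: The same dienone photorearrangement as in step 1 should give the 5-7 skeleton with 1'α-H and 10'α-OH, and C6', C7' and the 11'S methyl are carried over from 4.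

Step 4
Reactants: 5 isophotosantonic lactone
Product: 7 seco-tetraol (5'β-OH), via seco-trione 6 (not isolated)
Conditions: O3, CH2Cl2/MeOH, −78 °C; NaBH4, −78 to 0 °C
Reagents that add atoms: ozone, [O-][O+]=O
Why: Ozonolysis of the enone alkene cuts C4'-C5' and the borohydride work-up reduces the three ketones; hydride should reach C5' from the α face, opposite the pseudo-axial C2' chain, while the C3' and C4' carbinols (epimers) are lost in step 5.

Step 5
Reactants: 7 seco-tetraol
Product: 9 methyl acetal (2-methoxytetrahydrofuran cis-fused at C1'-C5'), via lactol 8 (not isolated)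
Conditions: NaIO4, THF/H2O, 0 °C; crude, PPTS, MeOH, rt
Reagents that add atoms: methanol, CO
Why: Malaprade glycol cleavage removes C4' and C15', the C3' aldehyde closes on the 5'β-hydroxyl, and acid-catalysed acetalisation masks the lactol (anomers), so C1' is never alpha to two carbonyl groups.

Step 6
Reactants: 9 methyl acetal
Product: 10 10'(14')-methylene acetal
Conditions: SOCl2, pyridine, CH2Cl2, −30 to 0 °C
Reagents that add atoms: none
Why: E2 dehydration of the tertiary chlorosulfite should take an unhindered C14' methyl hydrogen rather than the poorly aligned H1' or H9', giving the exocyclic alkene.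

Step 7
Reactants: 10 10'(14')-methylene acetal
Product: 11 14'-nor-10'-ketone
Conditions: O3, CH2Cl2, −78 °C; Me2S
Reagents that add atoms: ozone, [O-][O+]=O
Why: Ozonolysis of the only alkene in the molecule gives the cycloheptanone, and the acetal C-H reacts far more slowly at −78 °C.

Step 8
Reactants: 11 14'-nor-10'-ketone
Product: 12 10'-epi tertiary alcohol (10'β-OH, 10'α-Me)
Conditions: MeMgBr, CeCl3, THF, −78 °C
Reagents that add atoms: methylmagnesium bromide, C[Mg]Br
Why: In this organocerium-type Grignard 1,2-addition the ketone outruns the lactone at −78 °C, and methyl should arrive on the α face (the side of H1') because the cis-fused tetrahydrofuran covers the β face, which inverts C10' to the target configuration.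

Step 9
Reactants: 12 10'-epi tertiary alcohol
Product: 13 dihydrofuran TES ether
Conditions: TESOTf (3 equiv), iPr2NEt, CH2Cl2, 0 °C to rt
Reagents that add atoms: triethylsilyl triflate, CC[Si](CC)(CC)OS(=O)(=O)C(F)(F)F
Why: The silyl triflate and amine convert the acetal into the C2'=C3' enol ether (Gassman-type elimination) and silylate O10' in the same operation.

Step 10
Reactants: 13 dihydrofuran TES ether
Product: 14 primed aldehyde (C2' aldehyde, 5'β-formate)
Conditions: O3, CH2Cl2, −78 °C; Me2S; used at once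
Reagents that add atoms: ozone, [O-][O+]=O
Why: Ozonolysis of the electron-rich enol ether turns C2' into the aldehyde and leaves C3' as a formate on O5', so C5' stays at the alcohol level and the C1' stereocentre is not enolised.

Step 11
Reactants: 3 unprimed enone; 14 primed aldehyde
Product: 16 aldol adduct (C2-C2' bond), via lithium enolate 15 (not isolated)
Conditions: LDA (1.05 equiv), THF, −78 °C; 14; AcOH, −78 °C
Reagents that add atoms: none
Why: Kinetic alpha'-deprotonation of the cyclopentenone is followed by aldol addition on the α face of C2, anti to the C10 branch on C1, and the carbinol centre (epimers) disappears in step 12.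

Step 12
Reactants: 16 aldol adduct
Product: 18 (E)-2-alkylidene enone, via mesylate 17 (not isolated)
Conditions: MsCl, Et3N, CH2Cl2, 0 °C to rt
Reagents that add atoms: none
Why: Mesylation and E1cB loss of mesylate complete the aldol condensation, the E isomer (C1' anti to the carbonyl) is the usual outcome for 2-alkylidenecyclopentenones, and triethylamine is too weak to deprotonate C1'.

Step 13
Reactants: 18 (E)-2-alkylidene enone
Product: 19 C2'-propargyl ketone
Conditions: allenyltributylstannane, TiCl4, CH2Cl2, −78 °C; aq. NaHCO3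
Reagents that add atoms: allenyltributylstannane, C=C=C[Sn](CCCC)(CCCC)CCCC
Why: In this Lewis-acid conjugate propargylation (SE2' of an allenylstannane), allylic 1,3-strain holds H1' in the enone plane, quaternary C10' blocks one face of C2' so the arm adds to the other, and protonation of the enolate places the C2 side chain α, trans to C10.

Step 14
Reactants: 19 C2'-propargyl ketone
Product: 20 tosylhydrazone
Conditions: TsNHNH2, PPTS (cat.), THF, 4 Å MS, 50 °C
Reagents that add atoms: p-toluenesulfonyl hydrazide, Cc1ccc(cc1)S(=O)(=O)NN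
Why: Hydrazone condensation occurs at C3, the only ketone present because C5' is still a formate.

Step 15
Reactants: 20 tosylhydrazone
Product: 21 Δ3-ene (5α-H) formate
Conditions: catecholborane, CHCl3, −10 to 0 °C; NaOAc·3H2O, reflux
Reagents that add atoms: none
Why: In this Hutchins–Kabalka alkene-transposing reduction, hydride should add to C3 from the β face, anti to the C2 substituent, and loss of sulfinate and dinitrogen passes hydrogen suprafacially to the α face of C5, moving the alkene to C3=C4 and setting 5α-H cis to H1; the terminal alkyne is inert to catecholborane below room temperature.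

Step 16
Reactants: 21 Δ3-ene formate
Product: 22 5'β-alcohol
Conditions: KHCO3, MeOH, 0 °C
Reagents that add atoms: none
Why: Mild transesterification removes the formate far faster than either γ-lactone opens or C11 epimerises.

Step 17
Reactants: 22 5'β-alcohol
Product: 23 C5' ketone
Conditions: Dess–Martin periodinane, NaHCO3, CH2Cl2, rt
Reagents that add atoms: none
Why: Dess–Martin oxidation under buffered neutral conditions gives the alpha-acyloxy ketone without epimerising C1' or touching the alkene and alkyne.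

Step 18
Reactants: 23 C5' ketone
Product: 24 tetracyclic C5' carbinol (7-5-5-7)
Conditions: Me2AlCl, CH2Cl2, −78 to −20 °C; aq. Rochelle salt
Reagents that add atoms: none
Why: In this Lewis-acid intramolecular carbonyl-ene reaction, C3 of the trisubstituted alkene attacks the activated C5' ketone on the α face dictated by the tether (cis ring fusion, sets C3), and H5α passes to oxygen through a six-membered array, restoring C4=C5; the oxygen takes the concave position because C6' and its ring must point outward (sets C5').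

Step 19
Reactants: 24 tetracyclic C5' carbinol
Product: 25 tetracyclic enol lactone
Conditions: Burgess reagent, toluene, 60 °C
Reagents that add atoms: none
Why: Burgess syn-dehydration (Ei) should form the C5'=C6' enol lactone, because H1' and H3 stand trans to the sulfamate on the cyclopentane and only H6' lies on its side, while the C6' acyloxy group disfavours ionisation.

Step 20
Reactants: 25 tetracyclic enol lactone
Product: 27 key-step precursor (C5'=C6' TBS enol ether, C2' propargyl, methyl ester), via lithium enolate 26 (not isolated)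
Conditions: MeOH, n-BuLi, THF, −78 °C; 25, −78 to −40 °C; TBSOTf, −78 °C; Et3N-buffered work-up
Reagents that add atoms: lithium methoxide, [Li+].[O-]C; tert-butyldimethylsilyl triflate, CC(C)(C)[Si](C)(C)OS(=O)(=O)C(F)(F)F
Why: Alkoxide cleavage of an enol ester releases the enolate regiospecifically (House-type) and O-silylation traps it; methoxide should attack the activated enol-lactone carbonyl before the saturated lactone, so the enol is fixed at C5'=C6' and C7' and C11' are untouched.

Step 21
Reactants: 27 key-step precursor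
Product: 28 4'-methylene norbornane C6' ketone
Conditions: AuCl(PPh3) (10 mol %), AgBF4 (10 mol %), CH2Cl2/MeOH 10:1, rt to 40 °C
Reagents that add atoms: none
Why: The cationic monovalent-gold centre binds the terminal alkyne and C5' of the silyl enol ether attacks the inner alkyne carbon C4' anti to the metal; methanol then takes the silyl group and protonates the vinyl-gold bond, which frees the C6' ketone, the C4' exocyclic methylene and the catalyst. The closest known reaction type is the gold-catalysed carbocyclisation of silyl enol ethers onto alkynes (Conia-ene type), which is known to build quaternary carbons in bridged rings. The new bond closes the cyclopentane C1'-C2'-C3'-C4'-C5' in 5-exo-dig mode and, counted through C2 and C3, the six-membered ring C2-C2'-C3'-C4'-C5'-C3 in 6-exo-dig mode, which completes the bicyclo[2.2.1]heptane. The only new stereocentre, C5', is fixed by C2', because the three-atom arm sits on the concave face of the middle cyclopentane, 1,3-cis to one lobe of planar C5', and cannot reach the other face. The step needs exo rather than 6-endo attack (secured by the short tether and the terminal alkyne), carbon rather than oxygen attack (secured by the TES ethers on O10 and O10') and reaction at C5' rather than C7' (secured by the regiodefined enol silane of step 20).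

Step 22
Reactants: 28 4'-methylene norbornane C6' ketone
Product: 29 diol methylene ketone
Conditions: TBAF, AcOH (1:1), THF, 0 °C to rt
Reagents that add atoms: none
Why: Buffered fluoride desilylation frees both tertiary alcohols without the acid that would add 10'-OH to the nearby C4' methylene and without the base that would epimerise C7' or C11.

Step 23
Reactants: 29 diol methylene ketone
Product: 30 4'-endo-methyl ketone
Conditions: H2 (1 atm), [Ir(cod)(PCy3)(py)]PF6 (5 mol %), CH2Cl2, 0 °C
Reagents that add atoms: none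
Why: In this hydroxyl-directed homogeneous hydrogenation the 10'β-OH lies over the exo face of the C3'-C4' bridge, binds iridium there and delivers hydrogen from that face, pushing C15' endo (sets C4'), and the tetrasubstituted C4=C5 alkene is much slower.

Step 24
Reactants: 30 4'-endo-methyl ketone
Product: 32 target CNP0182139.1, via hydroxy ester 31 (not isolated)
Conditions: SmI2, THF/H2O, 0 °C; work-up; PPTS (cat.), CH2Cl2, rt
Reagents that add atoms: none
Why: Single-electron (ketyl) reduction with SmI2 should place the bulky samarium alkoxide in the open equatorial 6'α position, trans to the C7' chain, with the small proton entering from the crowded side (sets C6'), and the alkoxide then closes on the methyl ester by lactonisation.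

**Compound list**

1 | β-santonin, (11R)-3-oxoeudesma-1,4-dien-12,6α-olide | C[C@@H]1[C@@H]2CC[C@]3(C=CC(=O)C(=C3[C@H]2OC1=O)C)C | starting material
2 | 11-epi-isophotosantonic lactone, (11R)-10α-hydroxy-3-oxo-1αH-guai-4-en-12,6α-olide | CC1=C2[C@H]3OC(=O)[C@H](C)[C@@H]3CC[C@@](C)(O)[C@@H]2CC1=O | intermediate
3 | unprimed enone, 10-O-triethylsilyl ether of 2 | CC1=C2[C@H]3OC(=O)[C@H](C)[C@@H]3CC[C@@](C)(O[Si](CC)(CC)CC)[C@@H]2CC1=O | intermediate
4 | α-santonin | C[C@H]1[C@@H]2CC[C@]3(C=CC(=O)C(=C3[C@H]2OC1=O)C)C | starting material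
5 | isophotosantonic lactone, (11S)-10α-hydroxy-3-oxo-1αH-guai-4-en-12,6α-olide | CC1=C2[C@H]3OC(=O)[C@@H](C)[C@@H]3CC[C@@](C)(O)[C@@H]2CC1=O | intermediate
6 | 4',5'-seco-3',4',5'-trione | CC(=O)C(=O)C[C@@H]1C(=O)[C@H]2OC(=O)[C@@H](C)[C@@H]2CC[C@@]1(C)O | intermediate (not isolated)
7 | seco-tetraol, 5'β-OH, epimers at C3' and C4' | CC(O)C(O)C[C@@H]1[C@H](O)[C@H]2OC(=O)[C@@H](C)[C@@H]2CC[C@@]1(C)O | intermediate
8 | lactol O5'-C3', anomers | OC1C[C@@H]2[C@H](O1)[C@H]3OC(=O)[C@@H](C)[C@@H]3CC[C@@]2(C)O | intermediate (not isolated)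
9 | methyl acetal of 8, anomers, 10'α-OH | COC1C[C@@H]2[C@H](O1)[C@H]3OC(=O)[C@@H](C)[C@@H]3CC[C@@]2(C)O | intermediate
10 | 10'(14')-methylene acetal | COC1C[C@@H]2[C@H](O1)[C@H]3OC(=O)[C@@H](C)[C@@H]3CCC2=C | intermediate
11 | 14'-nor-10'-ketone | COC1C[C@@H]2[C@H](O1)[C@H]3OC(=O)[C@@H](C)[C@@H]3CCC2=O | intermediate
12 | 10'-epi tertiary alcohol, 10'β-OH, 10'α-Me | COC1C[C@@H]2[C@H](O1)[C@H]3OC(=O)[C@@H](C)[C@@H]3CC[C@]2(C)O | intermediate
13 | dihydrofuran (C2'=C3' enol ether), 10'-O-TES | C1=C[C@@H]2[C@H](O1)[C@H]3OC(=O)[C@@H](C)[C@@H]3CC[C@]2(C)O[Si](CC)(CC)CC | intermediate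
14 | primed aldehyde, C2' aldehyde on C1', 5'β-formate, 10'β-OTES | O=C[C@@H]1[C@H](OC=O)[C@H]2OC(=O)[C@@H](C)[C@@H]2CC[C@]1(C)O[Si](CC)(CC)CC | intermediate
15 | lithium C2=C3 enolate of 3 | CC1=C2[C@H]3OC(=O)[C@H](C)[C@@H]3CC[C@@](C)(O[Si](CC)(CC)CC)[C@@H]2C=C1[O-].[Li+] | intermediate (not isolated)
16 | aldol adduct, C2' carbinol epimers | CC1=C2[C@H]3OC(=O)[C@H](C)[C@@H]3CC[C@@](C)(O[Si](CC)(CC)CC)[C@@H]2[C@H](C1=O)C(O)[C@@H]4[C@H](OC=O)[C@H]5OC(=O)[C@@H](C)[C@@H]5CC[C@]4(C)O[Si](CC)(CC)CC | intermediate
17 | C2' mesylate of 16 | CC1=C2[C@H]3OC(=O)[C@H](C)[C@@H]3CC[C@@](C)(O[Si](CC)(CC)CC)[C@@H]2[C@H](C1=O)C(OS(C)(=O)=O)[C@@H]4[C@H](OC=O)[C@H]5OC(=O)[C@@H](C)[C@@H]5CC[C@]4(C)O[Si](CC)(CC)CC | intermediate (not isolated)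
18 | (E)-2-alkylidene enone, C2=C2' | CC1=C2[C@H]3OC(=O)[C@H](C)[C@@H]3CC[C@@](C)(O[Si](CC)(CC)CC)[C@@H]2/C(C1=O)=C\[C@@H]4[C@H](OC=O)[C@H]5OC(=O)[C@@H](C)[C@@H]5CC[C@]4(C)O[Si](CC)(CC)CC | intermediate
19 | C2'-propargyl ketone | CC1=C2[C@H]3OC(=O)[C@H](C)[C@@H]3CC[C@@](C)(O[Si](CC)(CC)CC)[C@@H]2[C@H](C1=O)[C@@H](CC#C)[C@@H]4[C@H](OC=O)[C@H]5OC(=O)[C@@H](C)[C@@H]5CC[C@]4(C)O[Si](CC)(CC)CC | intermediate
20 | C3 tosylhydrazone of 19 | CC1=C2[C@H]3OC(=O)[C@H](C)[C@@H]3CC[C@@](C)(O[Si](CC)(CC)CC)[C@@H]2[C@H](C1=NNS(=O)(=O)c6ccc(C)cc6)[C@@H](CC#C)[C@@H]4[C@H](OC=O)[C@H]5OC(=O)[C@@H](C)[C@@H]5CC[C@]4(C)O[Si](CC)(CC)CC | intermediate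
21 | Δ3-ene, 1α-H, 5α-H, 5'β-formate | CC1=C[C@H]([C@@H](CC#C)[C@@H]4[C@H](OC=O)[C@H]5OC(=O)[C@@H](C)[C@@H]5CC[C@]4(C)O[Si](CC)(CC)CC)[C@@H]2[C@H]1[C@H]3OC(=O)[C@H](C)[C@@H]3CC[C@@]2(C)O[Si](CC)(CC)CC | intermediate
22 | 5'β-alcohol | CC1=C[C@H]([C@@H](CC#C)[C@@H]4[C@H](O)[C@H]5OC(=O)[C@@H](C)[C@@H]5CC[C@]4(C)O[Si](CC)(CC)CC)[C@@H]2[C@H]1[C@H]3OC(=O)[C@H](C)[C@@H]3CC[C@@]2(C)O[Si](CC)(CC)CC | intermediate
23 | C5' ketone | CC1=C[C@H]([C@@H](CC#C)[C@@H]4C(=O)[C@H]5OC(=O)[C@@H](C)[C@@H]5CC[C@]4(C)O[Si](CC)(CC)CC)[C@@H]2[C@H]1[C@H]3OC(=O)[C@H](C)[C@@H]3CC[C@@]2(C)O[Si](CC)(CC)CC | intermediate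
24 | tetracyclic C5' carbinol, OH on the concave face | CC1=C2[C@H]3OC(=O)[C@H](C)[C@@H]3CC[C@@](C)(O[Si](CC)(CC)CC)[C@@H]2[C@H]2[C@@H](CC#C)[C@H]3[C@@](C)(O[Si](CC)(CC)CC)CC[C@H]4[C@H](C)C(=O)O[C@@H]4[C@]3(O)[C@@H]12 | intermediate
25 | tetracyclic C5'=C6' enol lactone | CC1=C2[C@H]3OC(=O)[C@H](C)[C@@H]3CC[C@@](C)(O[Si](CC)(CC)CC)[C@@H]2[C@H]2[C@@H](CC#C)[C@H]3[C@@](C)(O[Si](CC)(CC)CC)CC[C@H]4[C@H](C)C(=O)OC4=C3[C@@H]12 | intermediate
26 | lithium C5'=C6' enolate, methyl ester | CC1=C2[C@H]3OC(=O)[C@H](C)[C@@H]3CC[C@@](C)(O[Si](CC)(CC)CC)[C@@H]2[C@H]2[C@@H](CC#C)[C@H]3[C@@](C)(O[Si](CC)(CC)CC)CC[C@@H]([C@H](C)C(=O)OC)C([O-])=C3[C@@H]12.[Li+] | intermediate (not isolated)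
27 | key-step precursor, 7-5-5-7 tetracycle, C2' propargyl, C5'=C6' TBS enol ether, TES on O10 and O10' | CC1=C2[C@H]3OC(=O)[C@H](C)[C@@H]3CC[C@@](C)(O[Si](CC)(CC)CC)[C@@H]2[C@H]2[C@@H](CC#C)[C@H]3[C@@](C)(O[Si](CC)(CC)CC)CC[C@@H]([C@H](C)C(=O)OC)C(O[Si](C)(C)C(C)(C)C)=C3[C@@H]12 | intermediate
28 | key-step product, 4'-methylene norbornane C6' ketone | CC1=C2[C@H]3OC(=O)[C@H](C)[C@@H]3CC[C@@](C)(O[Si](CC)(CC)CC)[C@@H]2[C@H]2[C@H]3CC(=C)[C@]4([C@@H]3[C@@](C)(O[Si](CC)(CC)CC)CC[C@@H]([C@H](C)C(=O)OC)C4=O)[C@@H]12 | intermediate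
29 | diol methylene ketone | CC1=C2[C@H]3OC(=O)[C@H](C)[C@@H]3CC[C@@](C)(O)[C@@H]2[C@H]2[C@H]3CC(=C)[C@]4([C@@H]3[C@@](C)(O)CC[C@@H]([C@H](C)C(=O)OC)C4=O)[C@@H]12 | intermediate
30 | 4'-endo-methyl ketone | CC1=C2[C@H]3OC(=O)[C@H](C)[C@@H]3CC[C@@](C)(O)[C@@H]2[C@H]2[C@H]3C[C@@H](C)[C@]4([C@@H]3[C@@](C)(O)CC[C@@H]([C@H](C)C(=O)OC)C4=O)[C@@H]12 | intermediate
31 | 6'α-hydroxy ester | CC1=C2[C@H]3OC(=O)[C@H](C)[C@@H]3CC[C@@](C)(O)[C@@H]2[C@H]2[C@H]3C[C@@H](C)[C@]4([C@@H]3[C@@](C)(O)CC[C@@H]([C@H](C)C(=O)OC)[C@@H]4O)[C@@H]12 | intermediate (not isolated)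
32 | CNP0182139.1 | CC1=C2[C@H]3OC(=O)[C@H](C)[C@@H]3CC[C@@](C)(O)[C@@H]2[C@H]2[C@H]3C[C@@H](C)[C@]4([C@@H]3[C@@](C)(O)CC[C@H]3[C@H](C)C(=O)O[C@@H]34)[C@@H]12 | target

**Totals and risks**

Total step count: 24. Longest linear sequence: 22 steps (steps 3 to 24, from α-santonin).

Steps most likely to fail:

Step 21. Protodesilylation of the hindered enol silane by the protic co-solvent may outrun attack on the gold-bound alkyne. Loss of a TES ether may also let O10' add to the alkyne. The fallback makes the same bond by a radical route. It sets out from 27, where PhSeCl in CH2Cl2 at −78 °C should convert the enol silane regiospecifically into the C5' phenylselanyl ketone F1. Slow addition of Bu3SnH with AIBN in benzene at 80 °C should then give the tertiary C5' radical, which closes 5-exo-dig onto the alkyne and takes up hydrogen. This comes back to the route at 28.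

Step 18. The hindered ketone may not engage the alkene. The proton may be lost from C15 instead of C5, or the Lewis acid may strip the silyl ethers. The fallback reverses the roles by making C3 an allyl-metal centre. It sets out from 19:
- KHCO3 in MeOH gives the hydroxy enone F2.
- Dess–Martin periodinane gives the diketone F3.
- NaBH4 with CeCl3 (Luche reduction) should reduce only the enone carbonyl, from the β face, to the 3α-allylic alcohol F4.
- CBr4 and PPh3 (Appel reaction) give the allylic bromide F5.
- Indium powder in THF/H2O should close C3-C5' by an intramolecular Barbier allylation, in which the five-ring and the less crowded terminus C3 are favoured.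

This comes back to the route at 24.

Step 19. The concave tertiary hydroxyl may not take up the bulky sulfamoyl group, or ionisation may lead to the conjugated C3=C5' diene. The fallback reaches the oxygen as its alkoxide with a small electrophile. It sets out from 24, where KHMDS, then CS2 and MeI in THF at −78 °C, give the S-methyl xanthate F6. Warming F6 in toluene should trigger a Chugaev elimination through the only syn hydrogen, H6'. This comes back to the route at 25.

**Further compounds**

F1 | step 21 | C5' phenylselanyl C6' ketone | CC1=C2[C@H]3OC(=O)[C@H](C)[C@@H]3CC[C@@](C)(O[Si](CC)(CC)CC)[C@@H]2[C@H]2[C@@H](CC#C)[C@H]3[C@@](C)(O[Si](CC)(CC)CC)CC[C@@H]([C@H](C)C(=O)OC)C(=O)[C@@]3([Se]c4ccccc4)[C@@H]12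
F2 | step 18 | 5'β-hydroxy enone | CC1=C2[C@H]3OC(=O)[C@H](C)[C@@H]3CC[C@@](C)(O[Si](CC)(CC)CC)[C@@H]2[C@H](C1=O)[C@@H](CC#C)[C@@H]4[C@H](O)[C@H]5OC(=O)[C@@H](C)[C@@H]5CC[C@]4(C)O[Si](CC)(CC)CC
F3 | step 18 | C3,C5' diketone | CC1=C2[C@H]3OC(=O)[C@H](C)[C@@H]3CC[C@@](C)(O[Si](CC)(CC)CC)[C@@H]2[C@H](C1=O)[C@@H](CC#C)[C@@H]4C(=O)[C@H]5OC(=O)[C@@H](C)[C@@H]5CC[C@]4(C)O[Si](CC)(CC)CC
F4 | step 18 | 3α-allylic alcohol C5' ketone | CC1=C2[C@H]3OC(=O)[C@H](C)[C@@H]3CC[C@@](C)(O[Si](CC)(CC)CC)[C@@H]2[C@H]([C@H]1O)[C@@H](CC#C)[C@@H]4C(=O)[C@H]5OC(=O)[C@@H](C)[C@@H]5CC[C@]4(C)O[Si](CC)(CC)CC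
F5 | step 18 | 3β-allylic bromide C5' ketone | CC1=C2[C@H]3OC(=O)[C@H](C)[C@@H]3CC[C@@](C)(O[Si](CC)(CC)CC)[C@@H]2[C@H]([C@@H]1Br)[C@@H](CC#C)[C@@H]4C(=O)[C@H]5OC(=O)[C@@H](C)[C@@H]5CC[C@]4(C)O[Si](CC)(CC)CC
F6 | step 19 | C5' S-methyl xanthate of 24 | CC1=C2[C@H]3OC(=O)[C@H](C)[C@@H]3CC[C@@](C)(O[Si](CC)(CC)CC)[C@@H]2[C@H]2[C@@H](CC#C)[C@H]3[C@@](C)(O[Si](CC)(CC)CC)CC[C@H]4[C@H](C)C(=O)O[C@@H]4[C@]3(OC(=S)SC)[C@@H]12
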